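**Retrosynthetic overview** (positions follow the bicyclo[3.3.1]nonane numbering of the target: C1/C5 bridgeheads, C9 bridging ketone, C2–C3–C4 acylated enol bridge, C6–C7–C8 the other bridge, C1'/C2' the first two geranyl carbons)

1. Feature used: in ring A (C1–C9–C5–C6–C7–C8) C7 is a CH between C6H2 and quaternary C8 and carries C1'H2, whose neighbour C2' begins the (E)-trisubstituted olefin. A C6 radical adding to C7 of a vinyl group on C8 therefore forms C6–C7 and leaves a radical on C1', where an alkenyl–nickel species can attach C2'.
2. Last disconnections: enol methyl ether and aryl silyl ether, then the C3–aroyl bond (C3 lithiation of the bicyclic vinylogous ester 25).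
3. Key disconnection: C6–C7 and C1'–C2', giving the monocyclic ring B iodide 19 and alkenyl bromide 24.
4. 19 from a C5-formyl dearomatised phloroglucinol: prenylation of C5 anti to C8, then CHO to CH2OH to CH2I. C1–C8 comes from a dearomative ortho-Claisen rearrangement of the O9-neryl ether of a prenylated, formylated phloroglucinol monomethyl ether; the racemate is resolved as its (S)-1-phenylethylamine enaminone.
5. Ring order: ring B is the original benzene ring (dearomatised at C1, then at C5); ring A is closed in step 16.

Key step: step 16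

Remark: the target is an enolised 2,4-dione; its tautomers are treated as one compound, and the O-methyl group is carried on O4.
Remark: racemic 12 is entered with the SMILES of the enantiomer that is carried on.

**Step 1**
Reactants: 1 5-methoxyresorcinol
Product: 2 1-methoxy-3,5-bis(methoxymethoxy)benzene
Conditions: MOMCl, i-Pr2NEt, CH2Cl2, 0 °C → rt
Reagents that add atoms: chloromethyl methyl ether, COCCl
Why: O-alkylation of both phenols (acetal formation) gives the bis-MOM ether whose two OCH2OMe groups will direct metalation to the carbon between them.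

**Step 2**
Reactants: 2 1-methoxy-3,5-bis(methoxymethoxy)benzene; 3 prenyl bromide
Product: 5 2-prenyl bis-MOM ether, via aryllithium 4 (not isolated)
Conditions: n-BuLi, THF, 0 °C → rt; then CuI (10 mol %), 3, −78 °C → rt
Reagents that add atoms: none
Why: Directed ortho-metalation places lithium on the carbon flanked by both MOM ethers, and copper-catalysed SN2 allylation with prenyl bromide installs the prenyl group that becomes the C1 substituent.

**Step 3**
Reactants: 5 2-prenyl bis-MOM ether
Product: 6 5-methoxy-2-prenylresorcinol
Conditions: HCl (cat.), MeOH, 40 °C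
Reagents that add atoms: none
Why: Acid-catalysed acetal methanolysis removes both MOM groups under conditions mild enough to leave the ortho-prenyl phenol uncyclised.

**Step 4**
Reactants: 6 5-methoxy-2-prenylresorcinol
Product: 7 2,4-dihydroxy-6-methoxy-3-prenylbenzaldehyde
Conditions: MgCl2, Et3N, (CH2O)n, MeCN, reflux
Reagents that add atoms: paraformaldehyde (source of formaldehyde), C=O
Why: Casnati–Skattebøl ortho-formylation: the only free ring positions are the two equivalent carbons between OH and OMe, so one salicylaldehyde should form, whose formyl carbon is the future C6.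

**Step 5**
Reactants: 7 2,4-dihydroxy-6-methoxy-3-prenylbenzaldehyde
Product: 8 4-O-TBS ether of 7
Conditions: TBSCl (1.05 equiv), imidazole, DMF, 0 °C
Reagents that add atoms: tert-butyldimethylsilyl chloride, CC(C)(C)[Si](C)(C)Cl
Why: Selective silylation: the 4-OH, para to the formyl group, is the more acidic and accessible phenol, while the 2-OH is held in a hydrogen bond to the aldehyde.

**Step 6**
Reactants: 8 4-O-TBS ether of 7; 9 nerol
Product: 10 2-O-neryl 4-O-TBS benzaldehyde
Conditions: 9, PPh3, DIAD, THF, 0 °C → rt
Reagents that add atoms: none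
Why: Mitsunobu etherification of the remaining chelated phenol proceeds by SN2 at the primary allylic carbon of nerol and keeps the (Z)-olefin that later fixes the C1/C8 relative configuration.

**Step 7**
Reactants: 10 2-O-neryl 4-O-TBS benzaldehyde
Product: 11 2-O-neryl 4-hydroxy benzaldehyde
Conditions: TBAF, AcOH, THF, 0 °C
Reagents that add atoms: none
Why: Fluoride desilylation frees the phenol para to the formyl group, so that the cyclohexadienone formed in the next step can tautomerise at once and not migrate further.

**Step 8**
Reactants: 11 2-O-neryl 4-hydroxy benzaldehyde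
Product: 12 racemic hydroxymethylene dione (C1 and C8 set relative to each other)
Conditions: Eu(fod)3 (fod = 6,6,7,7,8,8,8-heptafluoro-2,2-dimethyloctane-3,5-dionate; 20 mol %), CHCl3, 50 °C
Reagents that add atoms: none
Why: Lewis-acid-catalysed dearomative ortho-Claisen rearrangement ([3,3]): europium chelated between the ether oxygen (O9) and the formyl oxygen activates the C–O bond, the formyl-bearing ortho carbon is blocked and electron-poor so the allyl unit goes to the prenylated carbon C1, and the chair transition state with the (Z)-olefin (homoprenyl axial, methyl equatorial on C8; prenyl axial on C1) sets C1 and C8 in the relative configuration of the target before proton shift from the para-OH gives the stable hydroxymethylene dione.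

**Step 9**
Reactants: 12 racemic hydroxymethylene dione; 13 (S)-1-phenylethylamine
Product: 14 enaminone (single diastereomer with C1 and C8 as in the target)
Conditions: 13 (1.05 equiv), MgSO4, CH2Cl2, rt; chromatographic separation of the two diastereomers
Reagents that add atoms: none
Why: Condensation of the hydroxymethylene ketone with the enantiopure amine (enaminone formation) should give two hydrogen-bonded, silica-stable diastereomers, so this is a classical resolution; the configuration of the retained isomer is to be assigned by crystallography.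

**Step 10**
Reactants: 14 enaminone
Product: 15 hydroxymethylene dione (single enantiomer)
Conditions: 1 M aq. HCl, THF, rt
Reagents that add atoms: water, O
Why: Acid hydrolysis of the vinylogous amide returns the hydroxymethylene ketone and releases the amine as its salt, while the vinylogous methyl ester is expected to survive dilute acid at room temperature.

**Step 11**
Reactants: 15 hydroxymethylene dione; 16 prenyl acetate
Product: 17 C5-quaternary aldehyde (C1, C5 and C8 set)
Conditions: 16, Pd(PPh3)4 (5 mol %), Cs2CO3, THF, rt
Reagents that add atoms: none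
Why: Tsuji–Trost allylation: the stabilised enolate attacks the unsubstituted terminus of the prenyl–palladium complex through C5 (O-allylation is reversible under palladium) on the ring face opposite the bulky tertiary C8 group at C1, so the formyl group (future C6) ends cis to C8.

**Step 12**
Reactants: 17 C5-quaternary aldehyde
Product: 18 C6 alcohol
Conditions: NaBH4, EtOH/CH2Cl2, −78 °C; AcOH quench
Reagents that add atoms: none
Why: Chemoselective borohydride reduction: the aldehyde is far more electrophilic than the ketone between two quaternary carbons and the vinylogous ester carbonyl, and the cold acidic quench avoids retro-aldol loss of formaldehyde.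

**Step 13**
Reactants: 18 C6 alcohol
Product: 19 C6 iodide (key-step precursor)
Conditions: PPh3, I2, imidazole, PhMe, 60 °C
Reagents that add atoms: iodine, II
Why: Appel-type iodination converts the neopentyl primary alcohol into the iodide through its alkoxyphosphonium ion without forming a free alkoxide.

**Step 14**
Reactants: 20 6-methylhept-5-en-2-one
Product: 22 6-methylhept-5-en-1-yne, via enol phosphate 21 (not isolated)
Conditions: LDA, THF, −78 °C; ClP(O)(OEt)2; then LDA (2.2 equiv), −78 °C → rt
Reagents that add atoms: none
Why: Methyl ketone to terminal alkyne conversion: kinetic deprotonation at the methyl group, O-phosphorylation and elimination from the enol phosphate.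

**Step 15**
Reactants: 22 6-methylhept-5-en-1-yne
Product: 24 (E)-1-bromo-2,6-dimethylhepta-1,5-diene, via alkenylalane 23 (not isolated)
Conditions: AlMe3, Cp2ZrCl2 (20 mol %), CH2Cl2, 0 °C → rt; then NBS, THF, −30 °C
Reagents that add atoms: trimethylaluminium, C[Al](C)C; N-bromosuccinimide, O=C1CCC(=O)N1Br
Why: Zirconium-catalysed Negishi carboalumination adds methyl and aluminium syn across the alkyne with aluminium on the terminal carbon, and bromodealumination with retention gives the (E)-alkenyl bromide.

**Step 16**
Reactants: 19 C6 iodide; 24 (E)-1-bromo-2,6-dimethylhepta-1,5-diene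
Product: 25 bicyclic vinylogous methyl ester (7-geranyl-1,5-diprenyl; target minus aroyl)
Conditions: NiBr2(dme) (20 mol %), 4,4'-di-tert-butyl-2,2'-bipyridine (24 mol %), Zn (3 equiv), 24 (3 equiv), DMA, 25 °C
Reagents that add atoms: none
Why: Low-valent nickel (from NiBr2(dme), the bipyridine and zinc) abstracts iodine from 19 to give the neopentyl C6 radical, which adds to C7 of the vinyl group on C8; the resulting primary C1' radical is captured by the alkenyl nickel bromide formed from 24, and reductive elimination from trivalent nickel forms C1'–C2' with retention of the (E)-olefin. The closest known reaction type is the nickel-catalysed reductive cyclization of alkyl-iodide-tethered alkenes with cross-electrophile capture by aryl or alkenyl bromides (alkene 1,2-dicarbofunctionalization). Ring A (C5–C6–C7–C8–C1–C9) closes 6-exo-trig through a chair spanning the cis 1,3-arms of ring B, whereas 7-endo attack at C1' would need a more strained bridged transition state. C7 is the only new stereocentre: in the chair the CH2 terminus lies equatorial because the axial position points at C2 and C4 of ring B, so the geranyl group ends equatorial as in the target. The step needs ring closure to outrun capture of the C6 radical by nickel and its 1,2-acyl shift onto C9, which the preorganised cis arms should favour, and needs capture of the C1' radical to outrun its 6-exo attack on the C8 homoprenyl olefin, which the excess of 24 and the nickel loading serve. The C1 prenyl group lies trans to the C6 arm and cannot be reached.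

**Step 17**
Reactants: 26 3-hydroxybenzoic acid
Product: 27 bis-TBS derivative (silyl ester and aryl silyl ether)
Conditions: TBSCl (2.3 equiv), imidazole, DMF, rt
Reagents that add atoms: tert-butyldimethylsilyl chloride, CC(C)(C)[Si](C)(C)Cl
Why: Silylation of both the phenol and the carboxylic acid.

**Step 18**
Reactants: 27 bis-TBS derivative
Product: 28 3-[(tert-butyldimethylsilyl)oxy]benzoyl chloride
Conditions: (COCl)2, DMF (cat.), CH2Cl2, 0 °C → rt
Reagents that add atoms: oxalyl chloride, O=C(Cl)C(=O)Cl
Why: Silyl esters are converted by oxalyl chloride/DMF (Vilsmeier-type activation) into acid chlorides under neutral conditions that leave the aryl silyl ether intact.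

**Step 19**
Reactants: 25 bicyclic vinylogous methyl ester; 28 3-[(tert-butyldimethylsilyl)oxy]benzoyl chloride
Product: 30 C3-aroyl bicyclic methyl enol ether, via C3-lithio vinylogous ester 29 (not isolated)
Conditions: LiTMP, THF, −78 °C; then 28, −78 → 0 °C
Reagents that add atoms: none
Why: Vinylic deprotonation of the vinylogous ester at C3 (the only acidic C–H, since both carbonyls are flanked by quaternary bridgeheads) and C-acylation of the vinyllithium with the aroyl chloride.

**Step 20**
Reactants: 30 C3-aroyl bicyclic methyl enol ether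
Product: 32 CNP0285073.1 (target), via phenol methyl ether 31 (not isolated)
Conditions: TBAF, THF, 0 °C; then LiCl, DMSO, 120 °C; aq. HCl work-up
Reagents that add atoms: none
Why: Fluoride desilylation of the aryl silyl ether, then SN2 demethylation of the vinylogous methyl ester by chloride, releases the enolised β-triketone without touching the olefins or the stereocentres.

**Compound list**

1 | 5-methoxybenzene-1,3-diol (5-methoxyresorcinol) | COc1cc(O)cc(O)c1 | starting material
2 | 1-methoxy-3,5-bis(methoxymethoxy)benzene | COCOc1cc(OC)cc(OCOC)c1 | intermediate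
3 | 1-bromo-3-methylbut-2-ene (prenyl bromide) | CC(C)=CCBr | starting material
4 | [4-methoxy-2,6-bis(methoxymethoxy)phenyl]lithium | [Li]c1c(OCOC)cc(OC)cc1OCOC | intermediate
5 | 5-methoxy-1,3-bis(methoxymethoxy)-2-(3-methylbut-2-en-1-yl)benzene | COCOc1cc(OC)cc(OCOC)c1CC=C(C)C | intermediate
6 | 5-methoxy-2-(3-methylbut-2-en-1-yl)benzene-1,3-diol | COc1cc(O)c(CC=C(C)C)c(O)c1 | intermediate
7 | 2,4-dihydroxy-6-methoxy-3-(3-methylbut-2-en-1-yl)benzaldehyde | O=Cc1c(O)c(CC=C(C)C)c(O)cc1OC | intermediate
8 | 4-[(tert-butyldimethylsilyl)oxy]-2-hydroxy-6-methoxy-3-(3-methylbut-2-en-1-yl)benzaldehyde | O=Cc1c(O)c(CC=C(C)C)c(O[Si](C)(C)C(C)(C)C)cc1OC | intermediate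
9 | nerol, (2Z)-3,7-dimethylocta-2,6-dien-1-ol | CC(C)=CCC/C(C)=C\CO | starting material
10 | 4-[(tert-butyldimethylsilyl)oxy]-2-{[(2Z)-3,7-dimethylocta-2,6-dien-1-yl]oxy}-6-methoxy-3-(3-methylbut-2-en-1-yl)benzaldehyde | O=Cc1c(OC/C=C(C)\CCC=C(C)C)c(CC=C(C)C)c(O[Si](C)(C)C(C)(C)C)cc1OC | intermediate
11 | 2-{[(2Z)-3,7-dimethylocta-2,6-dien-1-yl]oxy}-4-hydroxy-6-methoxy-3-(3-methylbut-2-en-1-yl)benzaldehyde | O=Cc1c(OC/C=C(C)\CCC=C(C)C)c(CC=C(C)C)c(O)cc1OC | intermediate
12 | racemic 3-(3,7-dimethylocta-1,6-dien-3-yl)-2-hydroxy-6-methoxy-3-(3-methylbut-2-en-1-yl)-4-oxocyclohexa-1,5-diene-1-carbaldehyde; ring C3 (target C1) and side-chain C3 (target C8) in the relative configuration of the target; the enantiomer carried on is drawn | O=CC1=C(O)[C@@](CC=C(C)C)(C(=O)C=C1OC)[C@@](C=C)(C)CCC=C(C)C | intermediate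
13 | (S)-1-phenylethylamine | C[C@H](N)c1ccccc1 | starting material
14 | 2-(3,7-dimethylocta-1,6-dien-3-yl)-5-methoxy-2-(3-methylbut-2-en-1-yl)-6-({[(1S)-1-phenylethyl]amino}methylidene)cyclohex-4-ene-1,3-dione; target C1 and C8 as in the target; N cis to the C9 carbonyl | C[C@H](N/C=C1\C(=O)[C@@](CC=C(C)C)(C(=O)C=C1OC)[C@@](C=C)(C)CCC=C(C)C)c1ccccc1 | intermediate
15 | 3-(3,7-dimethylocta-1,6-dien-3-yl)-2-hydroxy-6-methoxy-3-(3-methylbut-2-en-1-yl)-4-oxocyclohexa-1,5-diene-1-carbaldehyde, single enantiomer (target C1 and C8 as in the target) | O=CC1=C(O)[C@@](CC=C(C)C)(C(=O)C=C1OC)[C@@](C=C)(C)CCC=C(C)C | intermediate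
16 | 3-methylbut-2-en-1-yl acetate (prenyl acetate) | CC(=O)OCC=C(C)C | starting material
17 | 3-(3,7-dimethylocta-1,6-dien-3-yl)-6-methoxy-1,3-bis(3-methylbut-2-en-1-yl)-2,4-dioxocyclohex-5-ene-1-carbaldehyde; formyl cis to the octadienyl group; target C1, C5 and C8 set | O=C[C@]1(CC=C(C)C)C(=O)[C@@](CC=C(C)C)(C(=O)C=C1OC)[C@@](C=C)(C)CCC=C(C)C | intermediate
18 | 2-(3,7-dimethylocta-1,6-dien-3-yl)-6-(hydroxymethyl)-5-methoxy-2,6-bis(3-methylbut-2-en-1-yl)cyclohex-4-ene-1,3-dione; configuration as in 17 | OC[C@]1(CC=C(C)C)C(=O)[C@@](CC=C(C)C)(C(=O)C=C1OC)[C@@](C=C)(C)CCC=C(C)C | intermediate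
19 | 2-(3,7-dimethylocta-1,6-dien-3-yl)-6-(iodomethyl)-5-methoxy-2,6-bis(3-methylbut-2-en-1-yl)cyclohex-4-ene-1,3-dione; iodomethyl cis to the octadienyl group | IC[C@]1(CC=C(C)C)C(=O)[C@@](CC=C(C)C)(C(=O)C=C1OC)[C@@](C=C)(C)CCC=C(C)C | intermediate
20 | 6-methylhept-5-en-2-one | CC(=O)CCC=C(C)C | starting material
21 | diethyl 6-methylhepta-1,5-dien-2-yl phosphate | C=C(CCC=C(C)C)OP(=O)(OCC)OCC | intermediate
22 | 6-methylhept-5-en-1-yne | C#CCCC=C(C)C | intermediate
23 | [(1E)-2,6-dimethylhepta-1,5-dien-1-yl]dimethylaluminium | C[Al](C)/C=C(\C)CCC=C(C)C | intermediate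
24 | (E)-1-bromo-2,6-dimethylhepta-1,5-diene | Br/C=C(\C)CCC=C(C)C | intermediate
25 | 7-[(2E)-3,7-dimethylocta-2,6-dien-1-yl]-4-methoxy-8-methyl-8-(4-methylpent-3-en-1-yl)-1,5-bis(3-methylbut-2-en-1-yl)bicyclo[3.3.1]non-3-ene-2,9-dione; C1, C5, C7, C8 as in the target | CC(C)=CCC/C(C)=C/C[C@@H]1C[C@]2(CC=C(C)C)C(=O)[C@@](CC=C(C)C)(C(=O)C=C2OC)[C@@]1(C)CCC=C(C)C | intermediate
26 | 3-hydroxybenzoic acid | O=C(O)c1cccc(O)c1 | starting material
27 | tert-butyldimethylsilyl 3-[(tert-butyldimethylsilyl)oxy]benzoate | CC(C)(C)[Si](C)(C)OC(=O)c1cccc(O[Si](C)(C)C(C)(C)C)c1 | intermediate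
28 | 3-[(tert-butyldimethylsilyl)oxy]benzoyl chloride | O=C(Cl)c1cccc(O[Si](C)(C)C(C)(C)C)c1 | intermediate
29 | C3-lithio derivative of 25 | CC(C)=CCC/C(C)=C/C[C@@H]1C[C@]2(CC=C(C)C)C(=O)[C@@](CC=C(C)C)(C(=O)C([Li])=C2OC)[C@@]1(C)CCC=C(C)C | intermediate
30 | 3-{3-[(tert-butyldimethylsilyl)oxy]benzoyl} derivative of 25 | CC(C)=CCC/C(C)=C/C[C@@H]1C[C@]2(CC=C(C)C)C(=O)[C@@](CC=C(C)C)(C(=O)C(C(=O)c3cccc(O[Si](C)(C)C(C)(C)C)c3)=C2OC)[C@@]1(C)CCC=C(C)C | intermediate
31 | 3-(3-hydroxybenzoyl) derivative of 25 (O4-methyl ether of the target) | CC(C)=CCC/C(C)=C/C[C@@H]1C[C@]2(CC=C(C)C)C(=O)[C@@](CC=C(C)C)(C(=O)C(C(=O)c3cccc(O)c3)=C2OC)[C@@]1(C)CCC=C(C)C | intermediate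
32 | CNP0285073.1: 7-[(2E)-3,7-dimethylocta-2,6-dien-1-yl]-4-hydroxy-3-(3-hydroxybenzoyl)-8-methyl-8-(4-methylpent-3-en-1-yl)-1,5-bis(3-methylbut-2-en-1-yl)bicyclo[3.3.1]non-3-ene-2,9-dione | CC(C)=CCC/C(C)=C/C[C@@H]1C[C@]2(CC=C(C)C)C(=O)[C@@](CC=C(C)C)(C(=O)C(C(=O)c3cccc(O)c3)=C2O)[C@@]1(C)CCC=C(C)C | target

**Totals and risks**

Total step count: 20. Longest linear sequence: 16 steps (steps 1–13, 16, 19, 20).

Steps most likely to fail:

1. **Step 16.** The neopentyl C6 radical may be trapped by the alkenyl–nickel species before it closes the ring (open-chain alkenylation), or may attack the C9 carbonyl (Dowd–Beckwith-type acyl shift with ring expansion), or the cyclised C1' radical may add to the C8 homoprenyl olefin before nickel captures it. Fallback, from 19 back to 25: ring closure and coupling are separated. Iodine atom-transfer radical cyclization of 19 (hexabutylditin cat., visible light, benzene, 60 °C), in which no metal competes for the C6 radical, should give the bicyclic primary iodide F1. Zinc insertion (Zn dust, LiCl, THF/DMA) should give the alkylzinc iodide F2. Negishi coupling of F2 with 24 (Pd(PPh3)4, THF, 50 °C) should give 25.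

2. **Step 8.** After the first [3,3] shift the allyl unit may migrate on (Cope shift from C1 to the formyl-bearing C5 through the C9 enol, or to C3 followed by rearomatisation), and the Lewis acid may ionise the neryl ether with loss of olefin geometry. Fallback, from 11 to 14: 11 is condensed with 13 (MgSO4, CH2Cl2) to the aldimine F3, which is heated without catalyst (toluene, 110 °C). The dienone formed by the aromatic Claisen rearrangement should tautomerise to the N–H···O=C9 chelated enaminone, which has no C9 enol and so cannot undergo the onward Cope shift. The two diastereomeric enaminones are separated as in step 9 and the route is rejoined at 14.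

3. **Step 11.** The enolate may react at oxygen, the allyl unit may be attacked at its tertiary terminus, the face selectivity at C5 may be poor, or the formyl group of the product may be lost by base-induced retro-Claisen cleavage. Fallback, from 14 to 17: the enaminone 14 is deprotonated at nitrogen (KHMDS, THF, −78 °C) and C-alkylated at C5 with prenyl bromide 3 (alkylation of a metalated chiral enaminone), with C8 and the auxiliary both shielding the same face, to give the quaternary aldimine F4. Mild acid hydrolysis of F4 (1 M aq. HCl, THF) should give 17.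

**Further compounds**

F1 | step 16 | 7-(iodomethyl)-4-methoxy-8-methyl-8-(4-methylpent-3-en-1-yl)-1,5-bis(3-methylbut-2-en-1-yl)bicyclo[3.3.1]non-3-ene-2,9-dione, configuration as in 25 | IC[C@@H]1C[C@]2(CC=C(C)C)C(=O)[C@@](CC=C(C)C)(C(=O)C=C2OC)[C@@]1(C)CCC=C(C)C
F2 | step 16 | alkylzinc iodide formed from F1 at C1' | I[Zn]C[C@@H]1C[C@]2(CC=C(C)C)C(=O)[C@@](CC=C(C)C)(C(=O)C=C2OC)[C@@]1(C)CCC=C(C)C
F3 | step 8 | (E)-N-[(1S)-1-phenylethyl] aldimine of 11 | C[C@H](/N=C/c1c(OC/C=C(C)\CCC=C(C)C)c(CC=C(C)C)c(O)cc1OC)c1ccccc1
F4 | step 11 | (E)-N-[(1S)-1-phenylethyl] aldimine of 17 | C[C@H](/N=C/[C@]1(CC=C(C)C)C(=O)[C@@](CC=C(C)C)(C(=O)C=C1OC)[C@@](C=C)(C)CCC=C(C)C)c1ccccc1
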